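## Retrosynthetic overview

1. The ten-membered lactone is closed last, at the C1(=O)–O–C9 ester bond, from a seco acid whose two arms sit cis on the γ-lactone.
2. The hexahydrofuro[3,2-b]pyran comes from a flat 2,5-disubstituted furan: oxidative ring expansion to a 2H-pyran-3(6H)-one, anomeric reduction, then closure of the tetrahydrofuran ring at O1–C7a; the surplus C6 ketone is removed afterwards.
3. Enabling feature: the tetrahydropyran ring (O4, C5 with its CH3, C6, C7, C7a, C3a) has the oxygen pattern of a ring-expanded 2-(1-hydroxyethyl)furan, C7a is the β-carbon of that enone, and the enol oxygen O1 of the α-acyl γ-lactone is tied to C3a through the single CH2 (C3), exactly 5-exo to C7a.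
4. The cis α-acyl γ-lactone comes from Michael addition of a furyl β-keto ester to a 2,6-cis-2H-pyran-3(6H)-one (a second furan, same ring expansion), then SmI2 cleavage of the α-alkoxy ketone C–O bond and translactonisation (trans on the temporary pyranone becomes cis on the lactone).
5. Ring order: temporary pyranone, γ-lactone, tetrahydropyran plus tetrahydrofuran (key step), ten-membered lactone; stereocentres come from methyl (R)-3-hydroxybutanoate and two asymmetric transfer hydrogenations of 2-acylfurans.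

Key step: step 12

Remarks
- Locants: macrolide carbons run C1 (lactone C=O) to C9 (CH–CH3); the furopyran is O1, C2 (ylidene carbon), C3, C3a, O4, C5 (CH3), C6, C7, C7a. TBDPS = tert-butyldiphenylsilyl.
- The α-carbon of the 1,3-dicarbonyl unit in 16–20 is a keto/enol epimer mixture and is written without configuration; 9 and 19 are anomer mixtures; 22 and 23 are C6 epimer mixtures.
- Assumption: in the peracid oxidations the peracid oxygen ends in the ring ketone and the former furan oxygen becomes the lactol OH that is later lost.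

## Route

Step 1
Reactants: 1 methyl (R)-3-hydroxybutanoate
Product: 2 methyl (R)-3-(TBDPS-oxy)butanoate
Conditions: TBDPSCl, imidazole, DMF, rt
Reagents that add atoms: tert-butyl(chloro)diphenylsilane, CC(C)(C)[Si](Cl)(c1ccccc1)c1ccccc1
Why: Imidazole-promoted silylation of the secondary alcohol; the bulky silyl ether is chosen to survive the two acidic lactol reductions later in the route.

Step 2
Reactants: 2 methyl (R)-3-(TBDPS-oxy)butanoate
Product: 3 (R)-3-(TBDPS-oxy)butanoic acid
Conditions: LiOH, THF/H2O, rt; 1 M HCl work-up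
Reagents that add atoms: lithium hydroxide, [Li+].[OH-]
Why: Saponification of the methyl ester, which leaves the silyl ether and the stereocentre untouched.

Step 3
Reactants: 4 2-(furan-2-yl)acetic acid
Product: 5 allyl 2-(furan-2-yl)acetate
Conditions: allyl bromide, K2CO3, DMF, rt
Reagents that add atoms: allyl bromide, C=CCBr
Why: SN2 O-alkylation of the carboxylate gives an ester that can be removed at the end under neutral conditions.

Step 4
Reactants: 3 (R)-3-(TBDPS-oxy)butanoic acid; 5 allyl 2-(furan-2-yl)acetate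
Product: 7 allyl 2-{5-[(R)-3-(TBDPS-oxy)butanoyl]furan-2-yl}acetate, via mixed trifluoroacetic anhydride 6 (not isolated)
Conditions: 3, (CF3CO)2O, CH2Cl2, 0 °C; then 5, H3PO4 (cat.), 0 °C to rt
Reagents that add atoms: none
Why: Friedel–Crafts acylation through the mixed anhydride, in which the electron-rich 2-alkylfuran is acylated at its free α-position by the non-fluorinated acyl group.

Step 5
Reactants: 7 allyl 2-{5-[(R)-3-(TBDPS-oxy)butanoyl]furan-2-yl}acetate
Product: 8 allyl 2-{5-[(1R,3R)-1-hydroxy-3-(TBDPS-oxy)butyl]furan-2-yl}acetate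
Conditions: RuCl[(R,R)-TsDPEN](p-cymene) (1 mol %), HCO2H/Et3N azeotrope, rt
Reagents that add atoms: none
Why: Asymmetric transfer hydrogenation of a 2-furyl ketone, in which the (R,R) catalyst delivers hydride to the face that gives the R carbinol under catalyst control over the remote silyloxy centre.

Step 6
Reactants: 8 allyl 2-{5-[(1R,3R)-1-hydroxy-3-(TBDPS-oxy)butyl]furan-2-yl}acetate
Product: 10 allyl 2-{(2S,6R)-5-oxo-6-[(R)-2-(TBDPS-oxy)propyl]-5,6-dihydro-2H-pyran-2-yl}acetate (2,6-cis), via lactol 9 (not isolated)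
Conditions: mCPBA, CH2Cl2, 0 °C; then Et3SiH, CF3CO2H, −40 to 0 °C
Reagents that add atoms: 3-chloroperoxybenzoic acid, OOC(=O)c1cccc(Cl)c1
Why: Achmatowicz rearrangement of the furfuryl alcohol followed by ionic hydrogenation of the lactol, in which axial hydride attack on the oxocarbenium ion places the new C–H cis to the hydrogen of the carbinol-derived carbon and so sets the S configuration of the future C3.

Step 7
Reactants: 11 2-(furan-2-yl)acetonitrile
Product: 12 2-(5-acetylfuran-2-yl)acetonitrile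
Conditions: Ac2O, BF3·OEt2 (cat.), 0 °C to rt
Reagents that add atoms: acetic anhydride, CC(=O)OC(C)=O
Why: Friedel–Crafts acetylation of a 2-alkylfuran takes place at the free α-position.

Step 8
Reactants: 12 2-(5-acetylfuran-2-yl)acetonitrile
Product: 13 2-{5-[(R)-1-hydroxyethyl]furan-2-yl}acetonitrile
Conditions: RuCl[(R,R)-TsDPEN](p-cymene) (1 mol %), HCO2H/Et3N azeotrope, rt
Reagents that add atoms: none
Why: Asymmetric transfer hydrogenation of the 2-acetylfuran, in which the (R,R) catalyst gives the R alcohol that later becomes C5 of the furopyran.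

Step 9
Reactants: 13 2-{5-[(R)-1-hydroxyethyl]furan-2-yl}acetonitrile
Product: 15 methyl 4-{5-[(R)-1-hydroxyethyl]furan-2-yl}-3-oxobutanoate, via enamino ester 14 (not isolated)
Conditions: Zn, BrCH2CO2Me (slow addition), THF, reflux; then 1 M HCl, 0 °C to rt
Reagents that add atoms: methyl bromoacetate, COC(=O)CBr; water, O
Why: Blaise reaction, in which the zinc enolate of the bromoacetate adds to the nitrile and mild acid hydrolysis of the enamino ester gives the β-keto ester, while the carbinol is only held as its zinc alkoxide.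

Step 10
Reactants: 10 allyl 2-{(2S,6R)-5-oxo-6-[(R)-2-(TBDPS-oxy)propyl]-5,6-dihydro-2H-pyran-2-yl}acetate; 15 methyl 4-{5-[(R)-1-hydroxyethyl]furan-2-yl}-3-oxobutanoate
Product: 16 methyl 2-{(2S,3S,6R)-2-(2-allyloxy-2-oxoethyl)-5-oxo-6-[(R)-2-(TBDPS-oxy)propyl]tetrahydro-2H-pyran-3-yl}-4-{5-[(R)-1-hydroxyethyl]furan-2-yl}-3-oxobutanoate (2,3-trans, 2,6-cis)
Conditions: DBU (0.2 equiv), MeCN, 0 °C to rt
Reagents that add atoms: none
Why: Reversible Michael addition of the β-keto ester enolate to the enone carbon next to the acetate-bearing ring carbon, which under thermodynamic control places the new substituent equatorial and trans to that arm and thereby sets the future C4.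

Step 11
Reactants: 16 the Michael adduct
Product: 18 allyl 2-{(2S,3S)-4-(2-{5-[(R)-1-hydroxyethyl]furan-2-yl}acetyl)-5-oxo-3-[(R)-2-oxo-5-(TBDPS-oxy)hexyl]tetrahydrofuran-2-yl}acetate (2,3-cis), via hydroxy keto ester 17 (not isolated)
Conditions: SmI2, THF/MeOH, −78 °C; then PPTS (cat.), CH2Cl2, rt
Reagents that add atoms: none
Why: SmI2 reduces the α-alkoxy ketone to a ketyl that expels the ring oxygen (reductive cleavage of an α-hetero-substituted ketone), and the freed C3 hydroxyl then closes onto the methyl ester (5-exo-trig translactonisation), so that the trans relationship on the six-membered ring becomes the cis relationship of the two arms on the γ-lactone without any bond to a stereocentre being broken.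

Step 12
Reactants: 18 the furyl β-keto lactone
Product: 21 allyl 2-{(2S,3S,4E)-4-[(3aS,5R,7aS)-5-methyl-6-oxohexahydro-2H-furo[3,2-b]pyran-2(3H)-ylidene]-5-oxo-3-[(R)-2-oxo-5-(TBDPS-oxy)hexyl]tetrahydrofuran-2-yl}acetate, via Achmatowicz lactol 19 (not isolated), via cis-dihydropyranone 20 (not isolated)
Conditions: mCPBA, CH2Cl2, 0 °C; then Et3SiH, CF3CO2H, −40 to 0 °C; then Et3N, rt (one flask)
Reagents that add atoms: 3-chloroperoxybenzoic acid, OOC(=O)c1cccc(Cl)c1
Why: The peracid oxidises the electron-rich 2,5-dialkylfuran and the resulting ene-dione is trapped by the carbinol oxygen (Achmatowicz rearrangement, a 6-exo-trig hemiketalisation that closes the pyran ring of 19), after which acid ionises the lactol and Et3SiH reduces the cyclic oxocarbenium ion by axial hydride delivery (ionic hydrogenation of a lactol, the standard entry to 2,6-cis-dihydropyranones), so that C3a is set cis to the C5 methyl group fixed in step 8. After neutralisation the enol oxygen of the β-keto lactone adds to C7a, the enone β-carbon of 20, in a 5-exo-trig oxa-Michael addition that closes the tetrahydrofuran ring and forms the O1–C7a bond. The closest known reaction type is the oxa-Michael closure that follows C-alkylation of 1,3-dicarbonyl compounds on Achmatowicz pyranones and gives the same cis-fused furo[3,2-b]pyranone skeleton. C7a is controlled by the one-carbon tether, which can reach only the enone face that carries the C3a–CH2 bond, so the ring fusion is cis and the hydrogens at C3a, C5 and C7a end on one face. The step needs O- instead of C-attack, attack at C7a only, and the E alkene: C-attack would be a disfavoured 5-(enolendo)-exo-trig closure, C7a is the only electrophilic carbon once C3a has been reduced, and the E isomer (enol-ether oxygen anti to the lactone carbonyl, ring CH2 turned away from the substituted lactone carbon) is the thermodynamic one, reachable because the oxa-Michael addition is reversible. Chemoselectivity of the oxidation rests on the furan being far more nucleophilic than the terminal alkene of the allyl ester or the largely ketonised β-dicarbonyl unit.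

Step 13
Reactants: 21 the furopyranone
Product: 22 allyl 2-{(2S,3S,4E)-4-[(3aS,5R,7aS)-6-hydroxy-5-methylhexahydro-2H-furo[3,2-b]pyran-2(3H)-ylidene]-5-oxo-3-[(R)-2-oxo-5-(TBDPS-oxy)hexyl]tetrahydrofuran-2-yl}acetate (C6 epimers)
Conditions: NaBH4, MeOH/CH2Cl2, −78 °C
Reagents that add atoms: none
Why: Chemoselective borohydride reduction, since the six-membered α-alkoxy ketone is far more electrophilic than the acyclic dialkyl ketone of the side arm; the configuration of the new carbinol is irrelevant because this oxygen is removed.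

Step 14
Reactants: 22 the C6 alcohol
Product: 23 the O-(1H-imidazol-1-ylcarbonothioyl) derivative of 22
Conditions: 1,1'-thiocarbonyldiimidazole, DMAP (cat.), ClCH2CH2Cl, 60 °C
Reagents that add atoms: 1,1'-thiocarbonyldiimidazole, S=C(n1ccnc1)n1ccnc1
Why: Thioacylation of the secondary alcohol under neutral conditions gives the radical-labile ester for a Barton–McCombie deoxygenation without any base that could trigger β-elimination.

Step 15
Reactants: 23 the thiocarbonyl imidazolide
Product: 24 allyl 2-{(2S,3S,4E)-4-[(3aS,5R,7aS)-5-methylhexahydro-2H-furo[3,2-b]pyran-2(3H)-ylidene]-5-oxo-3-[(R)-2-oxo-5-(TBDPS-oxy)hexyl]tetrahydrofuran-2-yl}acetate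
Conditions: Bu3SnH, AIBN (cat.), toluene, 90 °C
Reagents that add atoms: none
Why: Barton–McCombie radical deoxygenation, in which the stannyl radical adds to the thiocarbonyl group, the secondary C–O bond fragments and the ring radical takes hydrogen from the stannane, while ketone, esters, silyl ether and the tetrasubstituted push–pull alkene are inert.

Step 16
Reactants: 24 the silyl ether
Product: 25 allyl 2-{(2S,3S,4E)-3-[(R)-5-hydroxy-2-oxohexyl]-4-[(3aS,5R,7aS)-5-methylhexahydro-2H-furo[3,2-b]pyran-2(3H)-ylidene]-5-oxotetrahydrofuran-2-yl}acetate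
Conditions: HF·pyridine, pyridine, THF, 0 °C to rt
Reagents that add atoms: none
Why: Buffered fluoride desilylation of the secondary silyl ether, which the vinylogous carbonate, the lactone and the allyl ester tolerate.

Step 17
Reactants: 25 the hydroxy allyl ester
Product: 26 2-{(2S,3S,4E)-3-[(R)-5-hydroxy-2-oxohexyl]-4-[(3aS,5R,7aS)-5-methylhexahydro-2H-furo[3,2-b]pyran-2(3H)-ylidene]-5-oxotetrahydrofuran-2-yl}acetic acid
Conditions: Pd(PPh3)4 (cat.), morpholine, THF, rt
Reagents that add atoms: none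
Why: Tsuji–Trost deallylation, in which zerovalent palladium ionises the allyl ester and morpholine captures the π-allyl complex, releasing the acid under neutral conditions.

Step 18
Reactants: 26 the seco acid
Product: 28 cordycicadin C, via mixed anhydride 27 (not isolated)
Conditions: 2-methyl-6-nitrobenzoic anhydride, DMAP, CH2Cl2, rt, slow addition at high dilution
Reagents that add atoms: none
Why: Shiina macrolactonisation, in which the mixed anhydride is activated by DMAP at the aliphatic carbonyl and the C9 hydroxyl closes the ten-membered ring at room temperature with retention at C9, helped by the cis-disposed arms on the γ-lactone.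

## Compound list

1 | methyl (R)-3-hydroxybutanoate | C[C@@H](O)CC(=O)OC | starting material
2 | methyl (R)-3-(TBDPS-oxy)butanoate | C[C@@H](O[Si](c1ccccc1)(c1ccccc1)C(C)(C)C)CC(=O)OC | intermediate
3 | (R)-3-(TBDPS-oxy)butanoic acid | C[C@@H](O[Si](c1ccccc1)(c1ccccc1)C(C)(C)C)CC(=O)O | intermediate
4 | 2-(furan-2-yl)acetic acid | OC(=O)Cc1ccco1 | starting material
5 | allyl 2-(furan-2-yl)acetate | C=CCOC(=O)Cc1ccco1 | intermediate
6 | (R)-3-(TBDPS-oxy)butanoic trifluoroacetic anhydride | C[C@@H](O[Si](c1ccccc1)(c1ccccc1)C(C)(C)C)CC(=O)OC(=O)C(F)(F)F | intermediate (not isolated)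
7 | allyl 2-{5-[(R)-3-(TBDPS-oxy)butanoyl]furan-2-yl}acetate | C[C@@H](O[Si](c1ccccc1)(c1ccccc1)C(C)(C)C)CC(=O)c1ccc(CC(=O)OCC=C)o1 | intermediate
8 | allyl 2-{5-[(1R,3R)-1-hydroxy-3-(TBDPS-oxy)butyl]furan-2-yl}acetate | C[C@@H](O[Si](c1ccccc1)(c1ccccc1)C(C)(C)C)C[C@@H](O)c1ccc(CC(=O)OCC=C)o1 | intermediate
9 | allyl 2-{(6R)-2-hydroxy-5-oxo-6-[(R)-2-(TBDPS-oxy)propyl]-5,6-dihydro-2H-pyran-2-yl}acetate (anomers) | C[C@@H](O[Si](c1ccccc1)(c1ccccc1)C(C)(C)C)C[C@H]1OC(O)(CC(=O)OCC=C)C=CC1=O | intermediate (not isolated)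
10 | allyl 2-{(2S,6R)-5-oxo-6-[(R)-2-(TBDPS-oxy)propyl]-5,6-dihydro-2H-pyran-2-yl}acetate | C[C@@H](O[Si](c1ccccc1)(c1ccccc1)C(C)(C)C)C[C@H]1O[C@@H](CC(=O)OCC=C)C=CC1=O | intermediate
11 | 2-(furan-2-yl)acetonitrile | N#CCc1ccco1 | starting material
12 | 2-(5-acetylfuran-2-yl)acetonitrile | CC(=O)c1ccc(CC#N)o1 | intermediate
13 | 2-{5-[(R)-1-hydroxyethyl]furan-2-yl}acetonitrile | C[C@@H](O)c1ccc(CC#N)o1 | intermediate
14 | methyl (Z)-3-amino-4-{5-[(R)-1-hydroxyethyl]furan-2-yl}but-2-enoate | C[C@@H](O)c1ccc(C/C(N)=C/C(=O)OC)o1 | intermediate (not isolated)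
15 | methyl 4-{5-[(R)-1-hydroxyethyl]furan-2-yl}-3-oxobutanoate | C[C@@H](O)c1ccc(CC(=O)CC(=O)OC)o1 | intermediate
16 | methyl 2-{(2S,3S,6R)-2-(2-allyloxy-2-oxoethyl)-5-oxo-6-[(R)-2-(TBDPS-oxy)propyl]tetrahydro-2H-pyran-3-yl}-4-{5-[(R)-1-hydroxyethyl]furan-2-yl}-3-oxobutanoate | C[C@@H](O[Si](c1ccccc1)(c1ccccc1)C(C)(C)C)C[C@H]1O[C@@H](CC(=O)OCC=C)[C@H](C(C(=O)OC)C(=O)Cc2ccc([C@@H](C)O)o2)CC1=O | intermediate
17 | allyl (3S,4S,9R)-3-hydroxy-4-(4-{5-[(R)-1-hydroxyethyl]furan-2-yl}-1-methoxy-1,3-dioxobutan-2-yl)-6-oxo-9-(TBDPS-oxy)decanoate | C[C@@H](O[Si](c1ccccc1)(c1ccccc1)C(C)(C)C)CCC(=O)C[C@@H](C(C(=O)OC)C(=O)Cc1ccc([C@@H](C)O)o1)[C@@H](O)CC(=O)OCC=C | intermediate (not isolated)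
18 | allyl 2-{(2S,3S)-4-(2-{5-[(R)-1-hydroxyethyl]furan-2-yl}acetyl)-5-oxo-3-[(R)-2-oxo-5-(TBDPS-oxy)hexyl]tetrahydrofuran-2-yl}acetate | C[C@@H](O[Si](c1ccccc1)(c1ccccc1)C(C)(C)C)CCC(=O)C[C@H]1C(C(=O)Cc2ccc([C@@H](C)O)o2)C(=O)O[C@H]1CC(=O)OCC=C | intermediate
19 | allyl 2-{(2S,3S)-4-{2-[(6R)-2-hydroxy-6-methyl-5-oxo-5,6-dihydro-2H-pyran-2-yl]acetyl}-5-oxo-3-[(R)-2-oxo-5-(TBDPS-oxy)hexyl]tetrahydrofuran-2-yl}acetate (anomers) | C[C@@H](O[Si](c1ccccc1)(c1ccccc1)C(C)(C)C)CCC(=O)C[C@H]1C(C(=O)CC2(O)C=CC(=O)[C@@H](C)O2)C(=O)O[C@H]1CC(=O)OCC=C | intermediate (not isolated)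
20 | allyl 2-{(2S,3S)-4-{2-[(2S,6R)-6-methyl-5-oxo-5,6-dihydro-2H-pyran-2-yl]acetyl}-5-oxo-3-[(R)-2-oxo-5-(TBDPS-oxy)hexyl]tetrahydrofuran-2-yl}acetate | C[C@@H](O[Si](c1ccccc1)(c1ccccc1)C(C)(C)C)CCC(=O)C[C@H]1C(C(=O)C[C@H]2C=CC(=O)[C@@H](C)O2)C(=O)O[C@H]1CC(=O)OCC=C | intermediate (not isolated)
21 | allyl 2-{(2S,3S,4E)-4-[(3aS,5R,7aS)-5-methyl-6-oxohexahydro-2H-furo[3,2-b]pyran-2(3H)-ylidene]-5-oxo-3-[(R)-2-oxo-5-(TBDPS-oxy)hexyl]tetrahydrofuran-2-yl}acetate | C[C@@H](O[Si](c1ccccc1)(c1ccccc1)C(C)(C)C)CCC(=O)C[C@H]1/C(=C2/C[C@@H]3O[C@H](C)C(=O)C[C@@H]3O2)C(=O)O[C@H]1CC(=O)OCC=C | intermediate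
22 | 6-hydroxy analogue of 21 (C6 epimers) | C[C@@H](O[Si](c1ccccc1)(c1ccccc1)C(C)(C)C)CCC(=O)C[C@H]1/C(=C2/C[C@@H]3O[C@H](C)C(O)C[C@@H]3O2)C(=O)O[C@H]1CC(=O)OCC=C | intermediate
23 | 6-O-(1H-imidazol-1-ylcarbonothioyl) derivative of 22 (C6 epimers) | C[C@@H](O[Si](c1ccccc1)(c1ccccc1)C(C)(C)C)CCC(=O)C[C@H]1/C(=C2/C[C@@H]3O[C@H](C)C(OC(=S)n4ccnc4)C[C@@H]3O2)C(=O)O[C@H]1CC(=O)OCC=C | intermediate
24 | allyl 2-{(2S,3S,4E)-4-[(3aS,5R,7aS)-5-methylhexahydro-2H-furo[3,2-b]pyran-2(3H)-ylidene]-5-oxo-3-[(R)-2-oxo-5-(TBDPS-oxy)hexyl]tetrahydrofuran-2-yl}acetate | C[C@@H](O[Si](c1ccccc1)(c1ccccc1)C(C)(C)C)CCC(=O)C[C@H]1/C(=C2/C[C@@H]3O[C@H](C)CC[C@@H]3O2)C(=O)O[C@H]1CC(=O)OCC=C | intermediate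
25 | allyl 2-{(2S,3S,4E)-3-[(R)-5-hydroxy-2-oxohexyl]-4-[(3aS,5R,7aS)-5-methylhexahydro-2H-furo[3,2-b]pyran-2(3H)-ylidene]-5-oxotetrahydrofuran-2-yl}acetate | C[C@@H](O)CCC(=O)C[C@H]1/C(=C2/C[C@@H]3O[C@H](C)CC[C@@H]3O2)C(=O)O[C@H]1CC(=O)OCC=C | intermediate
26 | 2-{(2S,3S,4E)-3-[(R)-5-hydroxy-2-oxohexyl]-4-[(3aS,5R,7aS)-5-methylhexahydro-2H-furo[3,2-b]pyran-2(3H)-ylidene]-5-oxotetrahydrofuran-2-yl}acetic acid | C[C@@H](O)CCC(=O)C[C@H]1/C(=C2/C[C@@H]3O[C@H](C)CC[C@@H]3O2)C(=O)O[C@H]1CC(=O)O | intermediate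
27 | mixed anhydride of 26 with 2-methyl-6-nitrobenzoic acid | C[C@@H](O)CCC(=O)C[C@H]1/C(=C2/C[C@@H]3O[C@H](C)CC[C@@H]3O2)C(=O)O[C@H]1CC(=O)OC(=O)c1c(C)cccc1[N+](=O)[O-] | intermediate (not isolated)
28 | cordycicadin C | C[C@@H]1CCC(=O)C[C@H]2/C(=C3/C[C@@H]4O[C@H](C)CC[C@@H]4O3)C(=O)O[C@H]2CC(=O)O1 | target

## Step count and risks

Total step count: 18
Longest linear sequence: 14 steps (1, 2, 4, 5, 6, 10 to 18)

Steps most likely to fail

Step 12. The one-flask sequence could be diverted by acid-promoted dehydration of the lactol towards an aromatised furan, by aldol attack of the C3 methylene on the chain ketone, or by a conjugate addition that stalls or reverts with β-elimination. The fallback sets out from 18 and forms the same O1–C7a bond by electrophilic activation of an isolated alkene instead of conjugate addition. Oxidation and silane reduction are run as two separate operations and the enone 20 is isolated. Luche reduction (NaBH4, CeCl3·7H2O, MeOH, −78 °C) of the conjugated ring ketone gives the allylic alcohol F1, with the hydroxyl trans to the methyl group. N-Iodosuccinimide (NaHCO3, MeCN, 0 °C) then triggers a 5-exo-trig iodoetherification in which the enol oxygen opens the iodonium ion at C7a; the tether again enforces the cis ring fusion, and anti addition puts iodine on C7 in the iodo ether F2. Bu3SnH/AIBN removes the iodine and gives one C6 epimer of 22, where the route is rejoined (step 13 is then not needed).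

Step 18. Closure of the ten-membered ring could lose out to oligomerisation, and the activated acyl species could undergo β-elimination of the γ-lactone oxygen, which is β to the activated carbonyl. The fallback sets out from 25 and avoids acyl activation by activating the carbinol carbon instead, with double inversion. An Appel reaction (CBr4, PPh3, CH2Cl2, 0 °C) gives the inverted secondary bromide F3. Deallylation as in step 17 gives the bromo acid F4. Cs2CO3 in DMF at high dilution then lets the caesium carboxylate displace bromide with a second inversion, which returns the R configuration at C9 and gives 28 directly.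

Step 4. The activated β-silyloxy acyl donor could lose the silyloxy group by β-elimination to a crotonyl species, and the furan could be trifluoroacetylated instead. The fallback sets out from 5 and makes the elimination product on purpose. Friedel–Crafts acylation with (E)-but-2-enoyl chloride (SnCl4, CH2Cl2, −78 °C) gives the enone F5. Copper-catalysed enantioselective conjugate borylation (CuCl, NaOtBu, a chiral ferrocenyl bisphosphine of the hand that gives the R product, B2pin2, MeOH) gives the β-boryl ketone F6. Oxidation with NaBO3·4H2O proceeds with retention to the β-hydroxy ketone F7, and silylation as in step 1 returns to 7.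

Further compounds
F1 | step 12 | allyl 2-{(2S,3S)-4-{2-[(2S,5S,6R)-5-hydroxy-6-methyl-5,6-dihydro-2H-pyran-2-yl]acetyl}-5-oxo-3-[(R)-2-oxo-5-(TBDPS-oxy)hexyl]tetrahydrofuran-2-yl}acetate | C[C@@H](O[Si](c1ccccc1)(c1ccccc1)C(C)(C)C)CCC(=O)C[C@H]1C(C(=O)C[C@H]2C=C[C@H](O)[C@@H](C)O2)C(=O)O[C@H]1CC(=O)OCC=C
F2 | step 12 | 7-iodo derivative of 22 (iodine trans to O1, 6-hydroxyl trans to the 5-methyl group, cis ring fusion) | C[C@@H](O[Si](c1ccccc1)(c1ccccc1)C(C)(C)C)CCC(=O)C[C@H]1/C(=C2/C[C@@H]3O[C@H](C)[C@@H](O)[C@@H](I)[C@@H]3O2)C(=O)O[C@H]1CC(=O)OCC=C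
F3 | step 18 | allyl 2-{(2S,3S,4E)-3-[(S)-5-bromo-2-oxohexyl]-4-[(3aS,5R,7aS)-5-methylhexahydro-2H-furo[3,2-b]pyran-2(3H)-ylidene]-5-oxotetrahydrofuran-2-yl}acetate | C[C@H](Br)CCC(=O)C[C@H]1/C(=C2/C[C@@H]3O[C@H](C)CC[C@@H]3O2)C(=O)O[C@H]1CC(=O)OCC=C
F4 | step 18 | 2-{(2S,3S,4E)-3-[(S)-5-bromo-2-oxohexyl]-4-[(3aS,5R,7aS)-5-methylhexahydro-2H-furo[3,2-b]pyran-2(3H)-ylidene]-5-oxotetrahydrofuran-2-yl}acetic acid | C[C@H](Br)CCC(=O)C[C@H]1/C(=C2/C[C@@H]3O[C@H](C)CC[C@@H]3O2)C(=O)O[C@H]1CC(=O)O
F5 | step 4 | allyl 2-{5-[(E)-but-2-enoyl]furan-2-yl}acetate | C/C=C/C(=O)c1ccc(CC(=O)OCC=C)o1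
F6 | step 4 | allyl 2-{5-[(R)-3-(4,4,5,5-tetramethyl-1,3,2-dioxaborolan-2-yl)butanoyl]furan-2-yl}acetate | C[C@@H](B1OC(C)(C)C(C)(C)O1)CC(=O)c1ccc(CC(=O)OCC=C)o1
F7 | step 4 | allyl 2-{5-[(R)-3-hydroxybutanoyl]furan-2-yl}acetate | C[C@@H](O)CC(=O)c1ccc(CC(=O)OCC=C)o1
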